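**Retrosynthetic overview**

1. Enabling feature: in the cyclohexane, the quaternary ring carbon (CH2OH and homofarnesyl) lies between the tertiary carbinol carbon C(OH)CH3 and the ring CH carrying the 3-hydroxypropyl chain, with CH2OH, OH and hydroxypropyl all cis. This 2-quaternary 1,3-dioxygenated array is the footprint of a 1,2-shift onto a 2,3-epoxy carbonyl unit, and the cis CH2OH/hydroxypropyl pair can be tied as a lactone.
2. Target ⇐ LiAlH4 opening of a cis-fused seven-membered lactone that carries a Weinreb amide ⇐ ring contraction of an α,β-epoxycycloheptanone through its cyclic hemiketal (key step).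
3. Epoxy ketone ⇐ hydroxyl-directed epoxidation of a cycloheptenol ⇐ Nozaki–Hiyama–Kishi closure of an alkenyl iodide onto an aldehyde.
4. Z tetrasubstituted enamide ⇐ temporary six-membered unsaturated lactone (intramolecular Horner–Wadsworth–Emmons) ⇐ Evans aldol of a five-carbon imide with an iodo-tetraenal made from farnesyl bromide by anti-carbomagnesiation.
5. Ring order: temporary six-membered lactone (opened again), cycloheptene, epoxide, oxane hemiketal, then cyclohexane plus seven-membered lactone in the key step; the lactone is opened in the last step.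

Key step: step 22

Remark: centres that are erased within the next steps (the phosphonate-bearing carbon of 20 to 22, the carbinol carbon of 26, the hemiketal carbon of 32) are left undefined in the SMILES; the six starting materials are taken as purchasable.

**Route**

Step 1
Reactants: 1 (2E,6E)-farnesyl bromide; 2 1-(trimethylsilyl)propyne
Product: 3 trimethyl[(6E,10E)-7,11,15-trimethylhexadeca-6,10,14-trien-1-yn-1-yl]silane
Conditions: 2, n-BuLi, THF, −78 to −20 °C; then 1, −78 °C to rt
Reagents that add atoms: none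
Why: the propargylic lithium reagent from 2 displaces the primary allylic bromide by SN2 at the CH2 carbon without allylic transposition (propargyl anion alkylation), so both E double bonds of 1 are carried over unchanged.

Step 2
Reactants: 3
Product: 5 (6E,10E)-7,11,15-trimethylhexadeca-6,10,14-trien-2-yn-1-ol, via lithium acetylide 4 (not isolated)
Conditions: MeLi·LiBr, THF, 0 °C to rt; then (CH2O)n, −78 °C to rt
Reagents that add atoms: formaldehyde (used as paraformaldehyde), C=O
Why: methyllithium attacks silicon and releases the lithium acetylide, which adds to formaldehyde (acetylide hydroxymethylation).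

Step 3
Reactants: 5
Product: 7 (2Z,6E,10E)-3-iodo-2,7,11,15-tetramethylhexadeca-2,6,10,14-tetraen-1-ol, via alkenylmagnesium chelate 6 (not isolated)
Conditions: MeMgBr (4 equiv), CuI (10 mol %), THF, −20 to 25 °C; then I2, −78 to 0 °C
Reagents that add atoms: methylmagnesium bromide, C[Mg]Br; iodine, I-I
Why: alkoxide-directed anti-carbomagnesiation of a 2-alkyn-1-ol puts the methyl group on the alkyne carbon next to CH2O and magnesium on the distal carbon in a five-membered chelate cis to CH2O, so iodinolysis with retention should give the Z tetrasubstituted alkenyl iodide.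

Step 4
Reactants: 7
Product: 8 (2Z,6E,10E)-1-bromo-3-iodo-2,7,11,15-tetramethylhexadeca-2,6,10,14-tetraene
Conditions: CBr4, PPh3, CH2Cl2, 0 °C
Reagents that add atoms: carbon tetrabromide, BrC(Br)(Br)Br
Why: Appel bromination converts the primary allylic alcohol under neutral conditions, and SN2 at the CH2 is favoured over allylic transposition because the other allylic terminus is fully substituted and carries iodine.

Step 5
Reactants: 8
Product: 9 (4Z,8E,12E)-5-iodo-4,9,13,17-tetramethyloctadeca-4,8,12,16-tetraenenitrile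
Conditions: MeCN (3 equiv), n-BuLi, THF, −78 °C; then 8, −78 to −40 °C
Reagents that add atoms: acetonitrile, CC#N
Why: SN2 alkylation of lithioacetonitrile by the reactive allylic bromide adds the two-carbon unit, and the alkenyl iodide is inert to this stabilised carbanion.

Step 6
Reactants: 9
Product: 10 (4Z,8E,12E)-5-iodo-4,9,13,17-tetramethyloctadeca-4,8,12,16-tetraenal
Conditions: iBu2AlH, toluene, −78 °C; then aq. potassium sodium tartrate
Reagents that add atoms: water, O
Why: nitrile half-reduction with iBu2AlH stops at the N-aluminoimine, which is hydrolysed to the aldehyde on work-up, and at −78 °C the alkenyl iodide and the trisubstituted alkenes are inert.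

Step 7
Reactants: 11 δ-valerolactone; 12 4-methoxybenzyl chloride
Product: 13 5-[(4-methoxybenzyl)oxy]pentanoic acid
Conditions: KOH, toluene, reflux; then aq. HCl
Reagents that add atoms: potassium hydroxide, [K+].[OH-]
Why: hydroxide opens the lactone and the primary alkoxide is etherified by the benzylic chloride (Williamson ether synthesis), any benzylic ester being saponified by the excess base before acidification.

Step 8
Reactants: 13; 14 (4S)-4-benzyl-1,3-oxazolidin-2-one
Product: 16 (4S)-4-benzyl-3-{5-[(4-methoxybenzyl)oxy]pentanoyl}-1,3-oxazolidin-2-one, via mixed pivalic anhydride 15 (not isolated)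
Conditions: t-BuCOCl, Et3N, THF, −20 °C; then 14, LiCl, −20 °C to rt
Reagents that add atoms: none
Why: mixed-anhydride N-acylation of the oxazolidinone (LiCl/Et3N protocol) gives the imide, and no stereocentre is at risk.

Step 9
Reactants: 16; 10
Product: 18 (4S)-4-benzyl-3-{(2S,3R,6Z,10E,14E)-3-hydroxy-7-iodo-2-[3-(4-methoxybenzyloxy)propyl]-6,11,15,19-tetramethylicosa-6,10,14,18-tetraenoyl}-1,3-oxazolidin-2-one, via dibutylboron Z-enolate 17 (not isolated)
Conditions: n-Bu2BOTf, iPr2NEt, CH2Cl2, 0 °C; then 10, −78 to 0 °C; then pH 7 buffer, MeOH, 30% H2O2, 0 °C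
Reagents that add atoms: none
Why: Evans syn aldol, in which the Z-boron enolate reacts through a chair (Zimmerman–Traxler) transition state on the face away from the benzyl group; this sets the side-chain-bearing CH (the later ring CH) in the required configuration, and the syn carbinol is oxidised away in step 12.

Step 10
Reactants: 18
Product: 19 (2R,3R,6Z,10E,14E)-7-iodo-2-[3-(4-methoxybenzyloxy)propyl]-6,11,15,19-tetramethylicosa-6,10,14,18-tetraene-1,3-diol
Conditions: LiBH4, MeOH (1 equiv), THF, 0 °C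
Reagents that add atoms: none
Why: LiBH4 reductively cleaves the N-acyl oxazolidinone to the primary alcohol (the auxiliary is recovered) without touching the alkenyl iodide or the 4-methoxybenzyl ether.

Step 11
Reactants: 19; 20 2-(diethoxyphosphoryl)propanoic acid
Product: 21 (2R,3R,6Z,10E,14E)-3-hydroxy-7-iodo-2-[3-(4-methoxybenzyloxy)propyl]-6,11,15,19-tetramethylicosa-6,10,14,18-tetraen-1-yl 2-(diethoxyphosphoryl)propanoate
Conditions: DCC, DMAP (cat.), CH2Cl2, −20 to 0 °C
Reagents that add atoms: none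
Why: Steglich esterification at low temperature should acylate the unhindered primary hydroxyl in preference to the flanked secondary one, which installs the phosphonate for ring closure.

Step 12
Reactants: 21
Product: 22 (2R,6Z,10E,14E)-7-iodo-2-[3-(4-methoxybenzyloxy)propyl]-6,11,15,19-tetramethyl-3-oxoicosa-6,10,14,18-tetraen-1-yl 2-(diethoxyphosphoryl)propanoate
Conditions: Dess–Martin periodinane, NaHCO3, CH2Cl2, 0 °C to rt
Reagents that add atoms: none
Why: buffered Dess–Martin oxidation converts the secondary alcohol into the ketone without a base strong enough to eliminate the β-acyloxy group or epimerise the adjacent CH.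

Step 13
Reactants: 22
Product: 23 (5S)-4-[(3Z,7E,11E)-4-iodo-3,8,12,16-tetramethylheptadeca-3,7,11,15-tetraen-1-yl]-5-[3-(4-methoxybenzyloxy)propyl]-3-methyl-5,6-dihydro-2H-pyran-2-one
Conditions: LiCl, DBU, MeCN, 0 °C to rt
Reagents that add atoms: none
Why: intramolecular Horner–Wadsworth–Emmons olefination closes the six-membered unsaturated lactone, and the ring forces the carbonyl carbon cis to the stereogenic CH, which fixes the Z geometry of the tetrasubstituted alkene independent of any kinetic preference.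

Step 14
Reactants: 23
Product: 24 (2Z,6Z,10E,14E)-3-[(2S)-1-hydroxy-5-(4-methoxybenzyloxy)pentan-2-yl]-7-iodo-N-methoxy-N,2,6,11,15,19-hexamethylicosa-2,6,10,14,18-pentaenamide
Conditions: MeNH(OMe)·HCl, AlMe3, CH2Cl2, 0 °C to rt; then aq. potassium sodium tartrate
Reagents that add atoms: N,O-dimethylhydroxylamine hydrochloride, CNOC.Cl
Why: aminolysis of the lactone by the chloroaluminium amide opens the ring to the Weinreb amide with the alkene geometry untouched and frees the primary alcohol for oxidation.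

Step 15
Reactants: 24
Product: 25 (2Z,6Z,10E,14E)-7-iodo-N-methoxy-3-[(2S)-5-(4-methoxybenzyloxy)-1-oxopentan-2-yl]-N,2,6,11,15,19-hexamethylicosa-2,6,10,14,18-pentaenamide
Conditions: Dess–Martin periodinane, NaHCO3, CH2Cl2, 0 °C; used at once
Reagents that add atoms: none
Why: buffered Dess–Martin oxidation gives the aldehyde under neutral conditions that should leave the α-stereocentre intact, the fully substituted enamide being twisted out of conjugation and so only weakly acidifying.

Step 16
Reactants: 25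
Product: 26 (2Z)-2-{(2S,3RS)-3-hydroxy-2-[3-(4-methoxybenzyloxy)propyl]-5-methyl-4-[(3E,7E)-4,8,12-trimethyltrideca-3,7,11-trien-1-yl]cyclohept-4-en-1-ylidene}-N-methoxy-N-methylpropanamide
Conditions: CrCl2 (8 equiv), NiCl2 (2 mol %), degassed DMSO–THF, 25 °C, 0.005 M, slow addition of 25
Reagents that add atoms: none
Why: Nozaki–Hiyama–Kishi reaction, in which zerovalent nickel inserts into the C–I bond and transmetalation gives an alkenyl species of trivalent chromium that adds to the aldehyde but not to the Weinreb amide; this closes the seven-membered ring with the ring alkene geometry already set in step 3, and the unselectively formed carbinol centre is erased in step 17.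

Step 17
Reactants: 26
Product: 27 (2Z)-N-methoxy-2-{(2S)-2-[3-(4-methoxybenzyloxy)propyl]-5-methyl-3-oxo-4-[(3E,7E)-4,8,12-trimethyltrideca-3,7,11-trien-1-yl]cyclohept-4-en-1-ylidene}-N-methylpropanamide
Conditions: Dess–Martin periodinane, NaHCO3, CH2Cl2, 0 °C
Reagents that add atoms: none
Why: Dess–Martin oxidation converges both carbinol epimers into one enone under neutral conditions.

Step 18
Reactants: 27
Product: 28 (2Z)-2-{(2S,3S)-3-hydroxy-2-[3-(4-methoxybenzyloxy)propyl]-5-methyl-4-[(3E,7E)-4,8,12-trimethyltrideca-3,7,11-trien-1-yl]cyclohept-4-en-1-ylidene}-N-methoxy-N-methylpropanamide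
Conditions: LiBH(s-Bu)3, THF, −78 °C
Reagents that add atoms: none
Why: 1,2-reduction by the bulky borohydride should occur anti to the neighbouring side chain, which allylic 1,3-strain with the exocyclic alkene holds pseudoaxial, giving the alcohol cis to that chain; the fully substituted enone resists conjugate reduction and the hindered Weinreb amide should be inert at −78 °C.

Step 19
Reactants: 28
Product: 29 (2Z)-2-{(1S,2S,3S,7R)-2-hydroxy-3-[3-(4-methoxybenzyloxy)propyl]-7-methyl-1-[(3E,7E)-4,8,12-trimethyltrideca-3,7,11-trien-1-yl]-8-oxabicyclo[5.1.0]octan-4-ylidene}-N-methoxy-N-methylpropanamide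
Conditions: VO(acac)2 (5 mol %), t-BuOOH, CH2Cl2, 0 °C to rt
Reagents that add atoms: tert-butyl hydroperoxide, CC(C)(C)OO
Why: hydroxyl-directed epoxidation is chemoselective for the allylic alkene and delivers oxygen syn to the hydroxyl, so both epoxide carbons are set cis to the side chain while the remote trisubstituted alkenes and the electron-poor enamide stay intact.

Step 20
Reactants: 29
Product: 30 (2Z)-N-methoxy-2-{(1R,3S,7R)-3-[3-(4-methoxybenzyloxy)propyl]-7-methyl-2-oxo-1-[(3E,7E)-4,8,12-trimethyltrideca-3,7,11-trien-1-yl]-8-oxabicyclo[5.1.0]octan-4-ylidene}-N-methylpropanamide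
Conditions: Dess–Martin periodinane, NaHCO3, CH2Cl2, 0 °C
Reagents that add atoms: none
Why: Dess–Martin oxidation gives the α,β-epoxy ketone and removes the carbinol hydrogen, which in the cis epoxy alcohol can lie antiperiplanar to the epoxide C–O bond and would compete as a migrating group.

Step 21
Reactants: 30
Product: 31 (2Z)-2-{(1R,3S,7R)-3-(3-hydroxypropyl)-7-methyl-2-oxo-1-[(3E,7E)-4,8,12-trimethyltrideca-3,7,11-trien-1-yl]-8-oxabicyclo[5.1.0]octan-4-ylidene}-N-methoxy-N-methylpropanamide
Conditions: DDQ, CH2Cl2–pH 7 phosphate buffer, 0 °C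
Reagents that add atoms: none
Why: oxidative cleavage of the 4-methoxybenzyl ether by DDQ at neutral pH frees the δ-hydroxyl without acid or base that would open the epoxide or enolise the ketone.

Step 22
Reactants: 31
Product: 33 (2Z)-2-[(5aS,9R,9aS)-9-hydroxy-9-methyl-1-oxo-9a-[(3E,7E)-4,8,12-trimethyltrideca-3,7,11-trien-1-yl]octahydro-2-benzoxepin-6(1H)-ylidene]-N-methoxy-N-methylpropanamide, via cyclic hemiketal 32 (not isolated)
Conditions: Al(OtBu)3 (2 equiv), toluene, 60 °C; then aq. potassium sodium tartrate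
Reagents that add atoms: none
Why: Proposed new method: the δ-hydroxy ketone closes by 6-exo-trig addition to hemiketal 32, whose aluminium alkoxide pushes the ring C–C bond that is antiperiplanar to the neighbouring epoxide C–O bond onto that epoxide carbon while aluminium pulls on the epoxide oxygen; this 1,2-shift contracts the cycloheptane to the cyclohexane and at the same time expands the oxane to the seven-membered lactone, the hemiketal carbon becoming the lactone carbonyl, and the closest known reaction types are the aluminium-alkoxide-promoted semipinacol rearrangement of tertiary 2,3-epoxy alcohols and the semibenzilic (quasi-Favorskii) ring contraction of α-halo ketones through their alkoxide adducts. The quaternary carbon is formed with inversion at the attacked epoxide carbon, the migrating CH keeps its configuration, and the tertiary carbinol keeps the configuration of the second epoxide carbon, so the cis relation of epoxide and side chain set in steps 18 and 19 becomes the all-cis acyl/OH/side-chain array. The step needs migration of the ring carbon only and cleavage of the proximal C–O bond only: the hemiketal carbon carries no hydrogen or other group able to migrate, the alkoxide sits next to the proximal epoxide carbon, and the tether allows only a cis-fused lactone. Al(OtBu)3 is chosen because it cannot transfer hydride to the ketone form and is too weak a Lewis acid to start cation–olefin cyclisation of the polyene chain.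

Step 23
Reactants: 33
Product: 34 (2Z)-2-{(2S,3R,4R)-4-hydroxy-3-(hydroxymethyl)-2-(3-hydroxypropyl)-4-methyl-3-[(3E,7E)-4,8,12-trimethyltrideca-3,7,11-trien-1-yl]cyclohexylidene}propanal (CNP0284886.2)
Conditions: LiAlH4, THF, −20 to 0 °C; then aq. potassium sodium tartrate
Reagents that add atoms: none
Why: LiAlH4 reduces the lactone to the two primary alcohols and converts the Weinreb amide into a chelated hemiaminal that releases the Z-enal only on work-up, so the target should be unveiled without protecting groups.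

**Compound list**

1 | (2E,6E)-farnesyl bromide | BrC/C=C(\C)CC/C=C(\C)CCC=C(C)C | starting material
2 | 1-(trimethylsilyl)propyne | CC#C[Si](C)(C)C | starting material
3 | trimethyl[(6E,10E)-7,11,15-trimethylhexadeca-6,10,14-trien-1-yn-1-yl]silane | C[Si](C)(C)C#CCC/C=C(\C)CC/C=C(\C)CCC=C(C)C | intermediate
4 | [(6E,10E)-7,11,15-trimethylhexadeca-6,10,14-trien-1-yn-1-yl]lithium (lithium acetylide, formed in the flask) | [Li]C#CCC/C=C(\C)CC/C=C(\C)CCC=C(C)C | intermediate
5 | (6E,10E)-7,11,15-trimethylhexadeca-6,10,14-trien-2-yn-1-ol | OCC#CCC/C=C(\C)CC/C=C(\C)CCC=C(C)C | intermediate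
6 | bromomagnesium alkoxide of the (2Z)-3-(bromomagnesio) allylic alcohol (alkenylmagnesium chelate, formed in the flask) | Br[Mg]OC/C(C)=C(\[Mg]Br)CC/C=C(\C)CC/C=C(\C)CCC=C(C)C | intermediate
7 | (2Z,6E,10E)-3-iodo-2,7,11,15-tetramethylhexadeca-2,6,10,14-tetraen-1-ol | OC/C(C)=C(\I)CC/C=C(\C)CC/C=C(\C)CCC=C(C)C | intermediate
8 | (2Z,6E,10E)-1-bromo-3-iodo-2,7,11,15-tetramethylhexadeca-2,6,10,14-tetraene | BrC/C(C)=C(\I)CC/C=C(\C)CC/C=C(\C)CCC=C(C)C | intermediate
9 | (4Z,8E,12E)-5-iodo-4,9,13,17-tetramethyloctadeca-4,8,12,16-tetraenenitrile | N#CCC/C(C)=C(\I)CC/C=C(\C)CC/C=C(\C)CCC=C(C)C | intermediate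
10 | (4Z,8E,12E)-5-iodo-4,9,13,17-tetramethyloctadeca-4,8,12,16-tetraenal | O=CCC/C(C)=C(\I)CC/C=C(\C)CC/C=C(\C)CCC=C(C)C | intermediate
11 | δ-valerolactone (oxan-2-one) | O=C1CCCCO1 | starting material
12 | 4-methoxybenzyl chloride | COc1ccc(CCl)cc1 | starting material
13 | 5-[(4-methoxybenzyl)oxy]pentanoic acid | COc1ccc(COCCCCC(=O)O)cc1 | intermediate
14 | (4S)-4-benzyl-1,3-oxazolidin-2-one | O=C1N[C@@H](Cc2ccccc2)CO1 | starting material
15 | 5-[(4-methoxybenzyl)oxy]pentanoic pivalic anhydride (formed in the flask) | COc1ccc(COCCCCC(=O)OC(=O)C(C)(C)C)cc1 | intermediate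
16 | (4S)-4-benzyl-3-{5-[(4-methoxybenzyl)oxy]pentanoyl}-1,3-oxazolidin-2-one | COc1ccc(COCCCCC(=O)N2[C@@H](Cc3ccccc3)COC2=O)cc1 | intermediate
17 | dibutylboron (Z)-enolate of 16 (formed in the flask) | CCCCB(CCCC)O/C(=C\CCCOCc1ccc(OC)cc1)N1[C@@H](Cc2ccccc2)COC1=O | intermediate
18 | (4S)-4-benzyl-3-{(2S,3R,6Z,10E,14E)-3-hydroxy-7-iodo-2-[3-(4-methoxybenzyloxy)propyl]-6,11,15,19-tetramethylicosa-6,10,14,18-tetraenoyl}-1,3-oxazolidin-2-one | O=C(N1[C@@H](Cc2ccccc2)COC1=O)[C@@H](CCCOCc1ccc(OC)cc1)[C@H](O)CC/C(C)=C(\I)CC/C=C(\C)CC/C=C(\C)CCC=C(C)C | intermediate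
19 | (2R,3R,6Z,10E,14E)-7-iodo-2-[3-(4-methoxybenzyloxy)propyl]-6,11,15,19-tetramethylicosa-6,10,14,18-tetraene-1,3-diol | OC[C@@H](CCCOCc1ccc(OC)cc1)[C@H](O)CC/C(C)=C(\I)CC/C=C(\C)CC/C=C(\C)CCC=C(C)C | intermediate
20 | 2-(diethoxyphosphoryl)propanoic acid (racemic) | CCOP(=O)(OCC)C(C)C(=O)O | starting material
21 | (2R,3R,6Z,10E,14E)-3-hydroxy-7-iodo-2-[3-(4-methoxybenzyloxy)propyl]-6,11,15,19-tetramethylicosa-6,10,14,18-tetraen-1-yl 2-(diethoxyphosphoryl)propanoate | CCOP(=O)(OCC)C(C)C(=O)OC[C@@H](CCCOCc1ccc(OC)cc1)[C@H](O)CC/C(C)=C(\I)CC/C=C(\C)CC/C=C(\C)CCC=C(C)C | intermediate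
22 | (2R,6Z,10E,14E)-7-iodo-2-[3-(4-methoxybenzyloxy)propyl]-6,11,15,19-tetramethyl-3-oxoicosa-6,10,14,18-tetraen-1-yl 2-(diethoxyphosphoryl)propanoate | CCOP(=O)(OCC)C(C)C(=O)OC[C@@H](CCCOCc1ccc(OC)cc1)C(=O)CC/C(C)=C(\I)CC/C=C(\C)CC/C=C(\C)CCC=C(C)C | intermediate
23 | (5S)-4-[(3Z,7E,11E)-4-iodo-3,8,12,16-tetramethylheptadeca-3,7,11,15-tetraen-1-yl]-5-[3-(4-methoxybenzyloxy)propyl]-3-methyl-5,6-dihydro-2H-pyran-2-one | CC1=C(CC/C(C)=C(\I)CC/C=C(\C)CC/C=C(\C)CCC=C(C)C)[C@H](CCCOCc2ccc(OC)cc2)COC1=O | intermediate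
24 | (2Z,6Z,10E,14E)-3-[(2S)-1-hydroxy-5-(4-methoxybenzyloxy)pentan-2-yl]-7-iodo-N-methoxy-N,2,6,11,15,19-hexamethylicosa-2,6,10,14,18-pentaenamide | CON(C)C(=O)/C(C)=C(/CC/C(C)=C(\I)CC/C=C(\C)CC/C=C(\C)CCC=C(C)C)[C@H](CCCOCc1ccc(OC)cc1)CO | intermediate
25 | (2Z,6Z,10E,14E)-7-iodo-N-methoxy-3-[(2S)-5-(4-methoxybenzyloxy)-1-oxopentan-2-yl]-N,2,6,11,15,19-hexamethylicosa-2,6,10,14,18-pentaenamide | CON(C)C(=O)/C(C)=C(/CC/C(C)=C(\I)CC/C=C(\C)CC/C=C(\C)CCC=C(C)C)[C@H](CCCOCc1ccc(OC)cc1)C=O | intermediate
26 | (2Z)-2-{(2S,3RS)-3-hydroxy-2-[3-(4-methoxybenzyloxy)propyl]-5-methyl-4-[(3E,7E)-4,8,12-trimethyltrideca-3,7,11-trien-1-yl]cyclohept-4-en-1-ylidene}-N-methoxy-N-methylpropanamide | OC1C(CC/C=C(\C)CC/C=C(\C)CCC=C(C)C)=C(C)CC/C(=C(\C)C(=O)N(C)OC)[C@@H]1CCCOCc1ccc(OC)cc1 | intermediate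
27 | (2Z)-N-methoxy-2-{(2S)-2-[3-(4-methoxybenzyloxy)propyl]-5-methyl-3-oxo-4-[(3E,7E)-4,8,12-trimethyltrideca-3,7,11-trien-1-yl]cyclohept-4-en-1-ylidene}-N-methylpropanamide | O=C1C(CC/C=C(\C)CC/C=C(\C)CCC=C(C)C)=C(C)CC/C(=C(\C)C(=O)N(C)OC)[C@@H]1CCCOCc1ccc(OC)cc1 | intermediate
28 | (2Z)-2-{(2S,3S)-3-hydroxy-2-[3-(4-methoxybenzyloxy)propyl]-5-methyl-4-[(3E,7E)-4,8,12-trimethyltrideca-3,7,11-trien-1-yl]cyclohept-4-en-1-ylidene}-N-methoxy-N-methylpropanamide (OH cis to the side chain) | O[C@@H]1C(CC/C=C(\C)CC/C=C(\C)CCC=C(C)C)=C(C)CC/C(=C(\C)C(=O)N(C)OC)[C@@H]1CCCOCc1ccc(OC)cc1 | intermediate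
29 | (2Z)-2-{(1S,2S,3S,7R)-2-hydroxy-3-[3-(4-methoxybenzyloxy)propyl]-7-methyl-1-[(3E,7E)-4,8,12-trimethyltrideca-3,7,11-trien-1-yl]-8-oxabicyclo[5.1.0]octan-4-ylidene}-N-methoxy-N-methylpropanamide (OH, epoxide oxygen and side chain all cis) | O[C@@H]1[C@]2(CC/C=C(\C)CC/C=C(\C)CCC=C(C)C)O[C@]2(C)CC/C(=C(\C)C(=O)N(C)OC)[C@@H]1CCCOCc1ccc(OC)cc1 | intermediate
30 | (2Z)-N-methoxy-2-{(1R,3S,7R)-3-[3-(4-methoxybenzyloxy)propyl]-7-methyl-2-oxo-1-[(3E,7E)-4,8,12-trimethyltrideca-3,7,11-trien-1-yl]-8-oxabicyclo[5.1.0]octan-4-ylidene}-N-methylpropanamide | O=C1[C@]2(CC/C=C(\C)CC/C=C(\C)CCC=C(C)C)O[C@]2(C)CC/C(=C(\C)C(=O)N(C)OC)[C@@H]1CCCOCc1ccc(OC)cc1 | intermediate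
31 | (2Z)-2-{(1R,3S,7R)-3-(3-hydroxypropyl)-7-methyl-2-oxo-1-[(3E,7E)-4,8,12-trimethyltrideca-3,7,11-trien-1-yl]-8-oxabicyclo[5.1.0]octan-4-ylidene}-N-methoxy-N-methylpropanamide | O=C1[C@]2(CC/C=C(\C)CC/C=C(\C)CCC=C(C)C)O[C@]2(C)CC/C(=C(\C)C(=O)N(C)OC)[C@@H]1CCCO | intermediate
32 | six-membered cyclic hemiketal of 31 (side-chain oxygen bonded to the former ketone carbon; hemiketal carbon as anomer mixture; formed in the flask) | OC12OCCC[C@H]1/C(=C(/C)C(=O)N(C)OC)CC[C@@]3(C)O[C@@]23CC/C=C(\C)CC/C=C(\C)CCC=C(C)C | intermediate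
33 | (2Z)-2-[(5aS,9R,9aS)-9-hydroxy-9-methyl-1-oxo-9a-[(3E,7E)-4,8,12-trimethyltrideca-3,7,11-trien-1-yl]octahydro-2-benzoxepin-6(1H)-ylidene]-N-methoxy-N-methylpropanamide | CC(C)=CCC/C(C)=C/CC/C(C)=C/CC[C@]12C(=O)OCCC[C@H]1/C(=C(/C)C(=O)N(C)OC)CC[C@@]2(C)O | intermediate
34 | (2Z)-2-{(2S,3R,4R)-4-hydroxy-3-(hydroxymethyl)-2-(3-hydroxypropyl)-4-methyl-3-[(3E,7E)-4,8,12-trimethyltrideca-3,7,11-trien-1-yl]cyclohexylidene}propanal (CNP0284886.2) | CC(C)=CCC/C(C)=C/CC/C(C)=C/CC[C@]1(CO)[C@@H](CCCO)/C(=C(/C)C=O)CC[C@@]1(C)O | target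

**Step count and risks**

Total steps: 23. Longest linear sequence: 21 steps (steps 1 to 6, then 9 to 23).

Steps most likely to fail:

1. Step 22 (Proposed new method). The aluminium hemiketal may fail to ionise the tetrasubstituted epoxide, or enolisation of the open keto form may epimerise the ring CH before the shift occurs. Fallback with known chemistry: it sets out from 29 and uses the tandem semipinacol rearrangement/Meerwein–Ponndorf–Verley reduction of a 2,3-epoxy alcohol with Al(OiPr)3 in iPrOH at 80 °C. The ring bond migrates onto the epoxide carbon to give the ring-contracted β-hydroxy aldehyde F1 in the flask, which is reduced at once to the 1,3-diol F2; here a competing hydride shift from the carbinol carbon has to be accepted and its product separated. DDQ at pH 7 then removes the 4-methoxybenzyl group to give the triol amide F3, and LiAlH4 at −20 °C reduces the Weinreb amide, which comes back to the route at 34.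

2. Step 16. Oxidative addition to the fully substituted alkenyl iodide may be slow, so that proto-deiodination or intermolecular addition competes with seven-membered ring closure. Fallback: it sets out from 25 and replaces the aldehyde addition by an intramolecular acylation (Parham-type cyclisation). Pinnick oxidation (NaClO2, NaH2PO4, 2-methylbut-2-ene) gives the carboxylic acid F4, carbodiimide coupling with MeNH(OMe)·HCl gives the bis-Weinreb amide F5, and iodine–lithium exchange with t-BuLi at −100 °C lets the alkenyllithium attack the only amide it can reach in a ring. This should give the enone directly and comes back to the route at 27.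

3. Step 13. β-Elimination of the phosphonoester through enolisation of the ketone (E1cB), with epimerisation of the adjacent CH, may outrun the olefination. Fallback: it sets out from 19 and builds the same lactone by a Reformatsky route under non-basic conditions. Selective acylation of the primary hydroxyl with 2-bromopropanoyl bromide and pyridine at −78 °C gives the bromo ester F6, Dess–Martin oxidation gives the keto bromo ester F7, and SmI2 in THF at −78 °C closes the ring to the β-hydroxy lactone F8. Dehydration with SOCl2/pyridine and then DBU toward the acidic α-hydrogen comes back to the route at 23, the ring again fixing the alkene geometry.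

**Further compounds**

F1 | step 22 | (2Z)-2-{(2S,3S,4R)-3-formyl-4-hydroxy-2-[3-(4-methoxybenzyloxy)propyl]-4-methyl-3-[(3E,7E)-4,8,12-trimethyltrideca-3,7,11-trien-1-yl]cyclohexylidene}-N-methoxy-N-methylpropanamide | CC(C)=CCC/C(C)=C/CC/C(C)=C/CC[C@]1(C=O)[C@@H](CCCOCc2ccc(OC)cc2)/C(=C(/C)C(=O)N(C)OC)CC[C@@]1(C)O
F2 | step 22 | (2Z)-2-{(2S,3R,4R)-4-hydroxy-3-(hydroxymethyl)-2-[3-(4-methoxybenzyloxy)propyl]-4-methyl-3-[(3E,7E)-4,8,12-trimethyltrideca-3,7,11-trien-1-yl]cyclohexylidene}-N-methoxy-N-methylpropanamide | CC(C)=CCC/C(C)=C/CC/C(C)=C/CC[C@]1(CO)[C@@H](CCCOCc2ccc(OC)cc2)/C(=C(/C)C(=O)N(C)OC)CC[C@@]1(C)O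
F3 | step 22 | (2Z)-2-{(2S,3R,4R)-4-hydroxy-3-(hydroxymethyl)-2-(3-hydroxypropyl)-4-methyl-3-[(3E,7E)-4,8,12-trimethyltrideca-3,7,11-trien-1-yl]cyclohexylidene}-N-methoxy-N-methylpropanamide | CC(C)=CCC/C(C)=C/CC/C(C)=C/CC[C@]1(CO)[C@@H](CCCO)/C(=C(/C)C(=O)N(C)OC)CC[C@@]1(C)O
F4 | step 16 | carboxylic acid corresponding to aldehyde 25 (CHO oxidised to CO2H; (2S) centre and all alkene geometries as in 25) | CON(C)C(=O)/C(C)=C(/CC/C(C)=C(\I)CC/C=C(\C)CC/C=C(\C)CCC=C(C)C)[C@H](CCCOCc1ccc(OC)cc1)C(=O)O
F5 | step 16 | bis-Weinreb amide from F4 (CO2H converted into C(=O)N(OMe)Me) | CON(C)C(=O)/C(C)=C(/CC/C(C)=C(\I)CC/C=C(\C)CC/C=C(\C)CCC=C(C)C)[C@H](CCCOCc1ccc(OC)cc1)C(=O)N(C)OC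
F6 | step 13 | primary 2-bromopropanoate of diol 19 (secondary hydroxyl free) | CC(Br)C(=O)OC[C@@H](CCCOCc1ccc(OC)cc1)[C@H](O)CC/C(C)=C(\I)CC/C=C(\C)CC/C=C(\C)CCC=C(C)C
F7 | step 13 | 3-oxo analogue of F6 (secondary hydroxyl oxidised to the ketone) | CC(Br)C(=O)OC[C@@H](CCCOCc1ccc(OC)cc1)C(=O)CC/C(C)=C(\I)CC/C=C(\C)CC/C=C(\C)CCC=C(C)C
F8 | step 13 | 4-hydroxy-3-methyl-tetrahydropyran-2-one with the iodo-tetraenyl chain on the carbinol carbon and the (4-methoxybenzyloxy)propyl chain on the (5R) carbon (β-hydroxy lactone; two new centres as a mixture) | CC1C(=O)OC[C@@H](CCCOCc2ccc(OC)cc2)C1(O)CC/C(C)=C(\I)CC/C=C(\C)CC/C=C(\C)CCC=C(C)C
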